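**Fast loss.** Within 25.0 min the dusk run has lost 76.0% of its starting material, far more than the 1% standing there as target, so the reading points to a path other than the target.

- dusk: starting material 0.020 M; reagent in the second phase 0.080 M; protic impurity 0.040 M; run made earlier
- flask: starting material 0.020 M; reagent in the second phase 0.0800 M; protic impurity 0.0200 M; time 6.0 h; volume of the second phase over the first 0.25

dusk run (percent of the starting material charged)

| time / min | target / % | starting material / % |
|---|---|---|
| 10.0 | 0 | 57 |
| 25.0 | 1 | 24 |
| 50.0 | 4 | 10 |
| 80.0 | 6 | 1 |
| 120 | 6 | 0 |

(scatter of a reading: 2 percentage points)

- target at 6.0 h, in percent of the starting material charged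
- part of the starting material charged that has reacted at 6.0 h

- in the second phase: reagent in the second phase; everything else is in the first
- charges count per volume of the first phase; a concentration in a rate is the amount of a species over the volume of its own phase; every rate counts per litre of the first phase
- the earlier runs hold the two phases in the same ratio of volumes as the flask asked about
- no earlier run changes the charge of protic impurity; that part of a forecast is a guess

**Ladder of clocks.** That reading gives a pseudo-first-order half-life τ of 12.1 min in the dusk run, the lowest rung. The next rung is a guess of this reckoning, since no earlier run changes the protic impurity: if the loss scales with that charge, 0.0200 M against 0.040 M stretches τ in the flask to 24.3 min. The dusk run reads 6% of target and 1% of starting material at 80.0 min, and 6% of target at 120 min. Stretched alike, the reckoned stop of the target in the flask lies near 2.67 h, earlier than the asked 6.0 h, the top rung. On that guess the flask counts 14.8 turnovers N, half-lives within the time, and with the protic impurity held at its charge the count leaves 0.00345% of the starting material. The count gives when the target stops, not how high.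

**The forecast.** It gives 12% of target and 99.5% reacted, on this ground: “If that diversion scales with impurity, halving it roughly doubles the yield”. The remainder by the count is smaller than the 0.500% that the forecast leaves.

**The result.** The flask gives 18.2% of target, above the forecast, and >99.9% reacted, within its tolerance.

    reagent in the reaction phase ⇌ reagent in the second phase, rate k1*([reagent in the reaction phase] - [reagent in the second phase]/K1) per volume of the first phase (partition coefficient = 19.0, kL = 2.00 × 10⁻⁴ s⁻¹)
    starting material + reagent in the reaction phase → target (k = 0.0230 M⁻¹ s⁻¹)
    starting material + protic impurity → quenched substrate (k = 0.0270 M⁻¹ s⁻¹)
    starting material + target → side product (k = 0.0170 M⁻¹ s⁻¹)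

**At rest.** At 3.00 h the flask holds 1.05% of starting material and 17.7% of target, just past the reckoned 2.67 h. The neighbour flask with 0.050 M of protic impurity counts 37.1 turnovers by the same guess and ends with 0% of starting material. At 60.0 h the flask still shows 18.2% of target and 27.8% of its protic impurity, while the reagent in the reaction phase has gone from 0.0130 M to 0.0131 M.

The numbers in the tables come from a simulation with constants of no real substance; scatter was added.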